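**Plan**
- The retrosynthesis first removes the C5 formyl carbon and the C3 protecting group of ring A (the acyl ring: C1 ester carbon, C2 methyl, oxygen at C3, C4 and C6). It then cuts ring A at C1–C6 and C2–C3.
- The feature used: C1–C2 of ring A are the two alkyne carbons of a but-2-ynoate already esterified to ring B (atraric acid). C3–C6 are the four chain carbons of a 4-alkoxyacetoacetate, oxygenated where ring A needs oxygen.
- Forward: a 4-(4-methoxybenzyloxy)acetoacetate is made and silylated twice to the diene (steps 1–3), and atraric acid is acylated at its 4-hydroxyl with but-2-ynoic acid (step 4).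
- Cycloaddition and aromatization build ring A, the only ring formed (step 5). Formylation at C5 and removal of the 4-methoxybenzyl (PMB) ether finish the target (steps 6–7).
- The target has no stereocentre, so only regiochemistry has to be controlled.

Key step: step 5

Assumption: the silyl enol ethers are drawn as their expected Z isomers and the cycloadduct as the suprafacial adduct; these geometries and the two sp3 carbons of the cycloadduct are erased on aromatization and do not affect the outcome.

**Step 1**
Reactants: 1 methyl 4-chloro-3-oxobutanoate; 2 4-methoxybenzyl alcohol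
Product: 4 methyl 4-[(4-methoxybenzyl)oxy]-3-oxobutanoate, via sodium 4-methoxybenzyl oxide 3 (not isolated)
Conditions: NaH (2.2 equiv), THF, 0 °C; then 1, 0 °C to rt; aq. HCl work-up
Reagents that add atoms: none
Why: Williamson etherification, in which the second equivalent of NaH holds the keto ester as its sodium enolate while the alkoxide displaces the primary chloride next to the ketone, the standard route to 4-alkoxyacetoacetates.

**Step 2**
Reactants: 4 methyl 4-[(4-methoxybenzyl)oxy]-3-oxobutanoate
Product: 5 methyl (2Z)-4-[(4-methoxybenzyl)oxy]-3-(trimethylsilyloxy)but-2-enoate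
Conditions: Me3SiCl, Et3N, toluene, rt
Reagents that add atoms: chlorotrimethylsilane, C[Si](C)(C)Cl
Why: Soft enolization and O-silylation of the β-keto ester (silyl enol ether formation) at the doubly activated C2 should give the conjugated β-silyloxy enoate, the usual first stage towards 1,3-bis(silyloxy) dienes.

**Step 3**
Reactants: 5 methyl (2Z)-4-[(4-methoxybenzyl)oxy]-3-(trimethylsilyloxy)but-2-enoate
Product: 7 (1Z,3Z)-1-methoxy-4-[(4-methoxybenzyl)oxy]-1,3-bis(trimethylsilyloxy)buta-1,3-diene, via lithium dienolate 6 (not isolated)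
Conditions: LiN(iPr)2, THF, −78 °C; then Me3SiCl, −78 to 0 °C; non-aqueous work-up, used crude
Reagents that add atoms: chlorotrimethylsilane, C[Si](C)(C)Cl
Why: Kinetic γ-deprotonation of the β-silyloxy enoate at the CH2 bearing the ether oxygen gives the extended lithium dienolate, which chlorotrimethylsilane traps on oxygen (silyl ketene acetal formation), as is established for 4-alkoxy-1,3-bis(silyloxy) dienes.

**Step 4**
Reactants: 8 methyl 2,4-dihydroxy-3,6-dimethylbenzoate (atraric acid); 9 but-2-ynoic acid
Product: 10 methyl 4-(but-2-ynoyloxy)-2-hydroxy-3,6-dimethylbenzoate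
Conditions: DCC, DMAP (cat.), CH2Cl2, 0 °C to rt
Reagents that add atoms: none
Why: Steglich esterification should acylate the 4-hydroxyl selectively, because the 2-hydroxyl is hydrogen-bonded to the ester carbonyl and flanked by a methyl group, the usual site selectivity of 2,4-dihydroxybenzoates.

**Step 5**
Reactants: 10 methyl 4-(but-2-ynoyloxy)-2-hydroxy-3,6-dimethylbenzoate; 7 (1Z,3Z)-1-methoxy-4-[(4-methoxybenzyl)oxy]-1,3-bis(trimethylsilyloxy)buta-1,3-diene
Product: 14 methyl 4-({4,6-dihydroxy-3-[(4-methoxybenzyl)oxy]-2-methylbenzoyl}oxy)-2-hydroxy-3,6-dimethylbenzoate, via aryl trimethylsilyl ether 11 (not isolated), via cyclohexa-1,4-diene cycloadduct 12 (not isolated), via tris(trimethylsilyl) ether 13 (not isolated)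
Conditions: N,O-bis(trimethylsilyl)acetamide (BSA), xylene, 60 °C; then 7 (2.5 equiv), 140 °C, sealed tube; then 1 M HCl, THF, 0 °C to rt
Reagents that add atoms: none
Why: Thermal [4+2] cycloaddition of the electron-rich diene to the aryl ynoate, probably asynchronous with bond C2–C3 (the ether-bearing diene terminus to the methyl-bearing β-carbon) leading and bond C1–C6 (ketene acetal carbon to the α-carbon) following, should give cyclohexa-1,4-diene 12, whose ketal carbon C6 loses methanol together with the C3 hydrogen to give arene 13, and aqueous acid then frees the three silyl ethers. The closest known reaction type is the Diels–Alder reaction and aromatization of 1-alkoxy-1,3-bis(silyloxy)buta-1,3-dienes with acetylenic esters to resorcylates, of which this is a more hindered member because C2 and C3 are both substituted. Ring A is closed as a six-membered carbocycle by intermolecular cycloaddition, both ring bonds forming in one operation (in the stepwise limit a Mukaiyama–Michael addition followed by closure onto the silyloxycarbenium carbon). No stereocentre survives, since the two sp3 carbons of 12 are set by suprafacial addition to the diene and are erased on aromatization. The step needs head-to-tail regiochemistry, which is secured because the largest HOMO coefficient of the diene lies on its ether-bearing terminus and the largest LUMO coefficient of the ynoate on its β-carbon, so the ester carbon ends up next to the C6 oxygen and the methyl next to the C3 ether. Prior silylation of the chelated ring B phenol with BSA removes the only acidic proton that could destroy the diene, and the aryl ester makes the ynoate a better acceptor than an alkyl but-2-ynoate.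

**Step 6**
Reactants: 14 methyl 4-({4,6-dihydroxy-3-[(4-methoxybenzyl)oxy]-2-methylbenzoyl}oxy)-2-hydroxy-3,6-dimethylbenzoate
Product: 15 methyl 4-({5-formyl-4,6-dihydroxy-3-[(4-methoxybenzyl)oxy]-2-methylbenzoyl}oxy)-2-hydroxy-3,6-dimethylbenzoate
Conditions: MgCl2, Et3N, (CH2O)n, THF, reflux; then 1 M HCl
Reagents that add atoms: paraformaldehyde (formaldehyde unit), C=O
Why: Magnesium-mediated ortho-formylation of a phenol (Casnati–Skattebøl reaction) should deliver formaldehyde from the magnesium phenoxides of the C4 and C6 hydroxyls to C5, the only unsubstituted carbon of ring A, with a second formaldehyde as the internal oxidant, while ring B has no free position ortho to its phenol.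

**Step 7**
Reactants: 15 methyl 4-({5-formyl-4,6-dihydroxy-3-[(4-methoxybenzyl)oxy]-2-methylbenzoyl}oxy)-2-hydroxy-3,6-dimethylbenzoate
Product: 16 methyl 4-[(5-formyl-3,4,6-trihydroxy-2-methylbenzoyl)oxy]-2-hydroxy-3,6-dimethylbenzoate (CNP0216802.0)
Conditions: CF3CO2H, anisole, CH2Cl2, 0 °C to rt
Reagents that add atoms: none
Why: Acidolysis of the 4-methoxybenzyl aryl ether (SN1 cleavage), with anisole trapping the benzylic cation by Friedel–Crafts alkylation, should free the C3 hydroxyl without touching the two esters or the chelated aldehyde.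

**Compound list**
1 | methyl 4-chloro-3-oxobutanoate (methyl 4-chloroacetoacetate) | COC(=O)CC(=O)CCl | starting material
2 | 4-methoxybenzyl alcohol | COc1ccc(CO)cc1 | starting material
3 | sodium 4-methoxybenzyl oxide (sodium (4-methoxyphenyl)methanolate) | [Na+].[O-]Cc1ccc(OC)cc1 | intermediate
4 | methyl 4-[(4-methoxybenzyl)oxy]-3-oxobutanoate | COC(=O)CC(=O)COCc1ccc(OC)cc1 | intermediate
5 | methyl (2Z)-4-[(4-methoxybenzyl)oxy]-3-(trimethylsilyloxy)but-2-enoate | COC(=O)/C=C(\O[Si](C)(C)C)COCc1ccc(OC)cc1 | intermediate
6 | lithium (1E,3Z)-1-methoxy-4-[(4-methoxybenzyl)oxy]-3-(trimethylsilyloxy)buta-1,3-dien-1-olate | CO/C([O-])=C/C(O[Si](C)(C)C)=C/OCc1ccc(OC)cc1.[Li+] | intermediate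
7 | (1Z,3Z)-1-methoxy-4-[(4-methoxybenzyl)oxy]-1,3-bis(trimethylsilyloxy)buta-1,3-diene | CO/C(O[Si](C)(C)C)=C/C(O[Si](C)(C)C)=C/OCc1ccc(OC)cc1 | intermediate
8 | methyl 2,4-dihydroxy-3,6-dimethylbenzoate (atraric acid) | COC(=O)c1c(C)cc(O)c(C)c1O | starting material
9 | but-2-ynoic acid | CC#CC(=O)O | starting material
10 | methyl 4-(but-2-ynoyloxy)-2-hydroxy-3,6-dimethylbenzoate | CC#CC(=O)Oc1cc(C)c(C(=O)OC)c(O)c1C | intermediate
11 | methyl 4-(but-2-ynoyloxy)-3,6-dimethyl-2-(trimethylsilyloxy)benzoate | CC#CC(=O)Oc1cc(C)c(C(=O)OC)c(O[Si](C)(C)C)c1C | intermediate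
12 | methyl 4-({6-methoxy-3-[(4-methoxybenzyl)oxy]-2-methyl-4,6-bis(trimethylsilyloxy)cyclohexa-1,4-diene-1-carbonyl}oxy)-3,6-dimethyl-2-(trimethylsilyloxy)benzoate, racemic, 6-methoxy cis to the 3-(4-methoxybenzyloxy) group | CO[C@@]1(O[Si](C)(C)C)C=C(O[Si](C)(C)C)[C@@H](OCc2ccc(OC)cc2)C(C)=C1C(=O)Oc1cc(C)c(C(=O)OC)c(O[Si](C)(C)C)c1C | intermediate
13 | methyl 4-({3-[(4-methoxybenzyl)oxy]-2-methyl-4,6-bis(trimethylsilyloxy)benzoyl}oxy)-3,6-dimethyl-2-(trimethylsilyloxy)benzoate | COC(=O)c1c(C)cc(OC(=O)c2c(C)c(OCc3ccc(OC)cc3)c(O[Si](C)(C)C)cc2O[Si](C)(C)C)c(C)c1O[Si](C)(C)C | intermediate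
14 | methyl 4-({4,6-dihydroxy-3-[(4-methoxybenzyl)oxy]-2-methylbenzoyl}oxy)-2-hydroxy-3,6-dimethylbenzoate | COC(=O)c1c(C)cc(OC(=O)c2c(C)c(OCc3ccc(OC)cc3)c(O)cc2O)c(C)c1O | intermediate
15 | methyl 4-({5-formyl-4,6-dihydroxy-3-[(4-methoxybenzyl)oxy]-2-methylbenzoyl}oxy)-2-hydroxy-3,6-dimethylbenzoate | COC(=O)c1c(C)cc(OC(=O)c2c(C)c(OCc3ccc(OC)cc3)c(O)c(C=O)c2O)c(C)c1O | intermediate
16 | methyl 4-[(5-formyl-3,4,6-trihydroxy-2-methylbenzoyl)oxy]-2-hydroxy-3,6-dimethylbenzoate (CNP0216802.0) | COC(=O)c1c(C)cc(OC(=O)c2c(C)c(O)c(O)c(C=O)c2O)c(C)c1O | target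

**Step count**
Total: 7 steps. Longest linear sequence: 6 steps (1, 2, 3, 5, 6, 7); the ring B branch is step 4.

**Steps most likely to fail**

Step 5. The cycloaddition may stall, because bond C2–C3 has to join two substituted carbons, while the diene is slowly consumed at 140 °C by silyl migration or protodesilylation. The fallback replaces the alkyne by the isomeric allene, whose central carbon is unhindered; cycloaddition of allenic esters with oxygenated dienes is an established way to ortho-methyl benzoates. It sets out from 8. Esterification of the 4-hydroxyl with buta-2,3-dienoic acid (2-chloro-1-methylpyridinium iodide, Et3N, CH2Cl2, 0 °C) should give methyl 4-(buta-2,3-dienoyloxy)-2-hydroxy-3,6-dimethylbenzoate F1. Silylation with BSA as in step 5 gives methyl 4-(buta-2,3-dienoyloxy)-3,6-dimethyl-2-(trimethylsilyloxy)benzoate F2. Diene 7 should then add across the α,β-double bond in toluene at 80–110 °C to give the methylidene cyclohexene adduct methyl 4-({6-methoxy-3-[(4-methoxybenzyl)oxy]-2-methylidene-4,6-bis(trimethylsilyloxy)cyclohex-4-ene-1-carbonyl}oxy)-3,6-dimethyl-2-(trimethylsilyloxy)benzoate F3 (drawn as the racemic endo, all-cis adduct; its configuration is irrelevant). F3 aromatizes by loss of methanol and a 1,3-hydrogen shift of the exocyclic double bond into the ring, and so comes back to the route at 13, which the acid work-up of step 5 turns into 14. The same two ring bonds, C1–C6 and C2–C3, are formed.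

Step 6. The formylation may stop short, because the three phenols and the salicylate-type chelates tie up the magnesium and the ester deactivates ring A; the ring may also be captured by a second arene to give a diarylmethane. The fallback reverses the order of the last two operations and uses an electrophilic formylation. It sets out from 14. Acidolysis (CF3CO2H, anisole, CH2Cl2, 0 °C) should give methyl 2-hydroxy-3,6-dimethyl-4-[(3,4,6-trihydroxy-2-methylbenzoyl)oxy]benzoate F4, which is handled under argon because of its hydroquinone-like ring. Rieche formylation (Cl2CHOMe, TiCl4, CH2Cl2, −78 to 0 °C; aqueous HCl) should then attack C5, the only unsubstituted carbon of ring A, and the route is rejoined at 16.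

Step 3. The dienolate formation may be unselective (competing deprotonation at C2, C-silylation), and the diene may lose a silyl group on handling, giving material too impure for step 5. The fallback avoids the lithium dienolate altogether. It sets out from 4 and reaches 7 in one operation by double soft enolization with Me3SiOTf (2.2 equiv) and Et3N in Et2O at 0 °C, followed by filtration under argon. It makes no compound outside the list (entry F0).

**Further compounds**
F1 | step 5 | methyl 4-(buta-2,3-dienoyloxy)-2-hydroxy-3,6-dimethylbenzoate | C=C=CC(=O)Oc1cc(C)c(C(=O)OC)c(O)c1C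
F2 | step 5 | methyl 4-(buta-2,3-dienoyloxy)-3,6-dimethyl-2-(trimethylsilyloxy)benzoate | C=C=CC(=O)Oc1cc(C)c(C(=O)OC)c(O[Si](C)(C)C)c1C
F3 | step 5 | methyl 4-({6-methoxy-3-[(4-methoxybenzyl)oxy]-2-methylidene-4,6-bis(trimethylsilyloxy)cyclohex-4-ene-1-carbonyl}oxy)-3,6-dimethyl-2-(trimethylsilyloxy)benzoate, racemic, all-cis | CO[C@@]1(O[Si](C)(C)C)C=C(O[Si](C)(C)C)[C@@H](OCc2ccc(OC)cc2)C(=C)[C@H]1C(=O)Oc1cc(C)c(C(=O)OC)c(O[Si](C)(C)C)c1C
F4 | step 6 | methyl 2-hydroxy-3,6-dimethyl-4-[(3,4,6-trihydroxy-2-methylbenzoyl)oxy]benzoate | COC(=O)c1c(C)cc(OC(=O)c2c(C)c(O)c(O)cc2O)c(C)c1O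
F0 | step 3 | none | none
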